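**Retrosynthetic overview**
- Feature: ring C (O1, C2, C3, C4, C4a, C8a), its exocyclic carbon C8 and the oxygen on C8 are the skeleton of kojic acid. The 5-OH of kojic acid serves as the coupling handle at C3. C7, C6 and C5 of ring A form a 1,3-dicarbonyl chain that hangs from C8.
- Last skeletal disconnection, C4a–C5 (ring A): vinylogous Claisen closure of the chain C8(OMe)–C7(=O)–C6H2–C5O2Me on the intact pyranone, followed by aromatisation. Only a 3'-O-MOM group then remains to be removed.
- Chain: C6–C7 by decarboxylative Claisen condensation with a malonate half-ester. C7–C8 by carboxylation of the lateral dienolate of the 2-methoxymethylpyranone.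
- C3–C1': Suzuki coupling of the O-methylated kojic acid 5-triflate with a ring B boronate. The boronate comes from sterically controlled C–H borylation of protected 2,3-dimethoxyphenol.
- Ring order: ring C is bought, ring B is attached, ring A is formed last.

Key step: step 8

Remark: isoflavone numbering (O1, C2 … C8a) is used for these atoms in all intermediates. The target is achiral, and the C8 centre of the chain intermediates is racemic, labile and erased on aromatisation.

**Step 1**
Reactants: 1 kojic acid
Product: 2 6-(hydroxymethyl)-4-oxo-4H-pyran-3-yl trifluoromethanesulfonate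
Conditions: PhNTf2 (1.05 equiv), Et3N (1.2 equiv), DMF, 0 °C to rt
Reagents that add atoms: N-phenylbis(trifluoromethanesulfonimide), O=S(=O)(C(F)(F)F)N(c1ccccc1)S(=O)(=O)C(F)(F)F
Why: Chemoselective O-triflation: Et3N ionises only the enolic 5-OH, which is far more acidic than the primary alcohol, and the mild triflyl donor PhNTf2 reacts with such oxyanions but not with a neutral primary alcohol, so C3 is armed for cross-coupling without protecting the CH2OH arm.

**Step 2**
Reactants: 2 6-(hydroxymethyl)-4-oxo-4H-pyran-3-yl trifluoromethanesulfonate
Product: 3 6-(methoxymethyl)-4-oxo-4H-pyran-3-yl trifluoromethanesulfonate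
Conditions: Ag2O (2 equiv), MeI (10 equiv), 4 Å MS, CH2Cl2, dark, rt to 40 °C
Reagents that add atoms: iodomethane, CI
Why: Purdie methylation etherifies the primary alcohol under essentially neutral conditions, which keeps the kojic acid oxygen as the future 8-methoxy oxygen, spares the base-labile enol triflate and avoids hard methylating agents (MeOTf, Me3OBF4) that would alkylate the C4 carbonyl oxygen to a pyrylium salt.

**Step 3**
Reactants: 4 2,3-dimethoxyphenol
Product: 5 1,2-dimethoxy-3-(methoxymethoxy)benzene
Conditions: MOMCl (1.3 equiv), iPr2NEt (1.5 equiv), CH2Cl2, 0 °C to rt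
Reagents that add atoms: chloromethyl methyl ether, COCCl
Why: Standard O-alkylation of a phenol to its MOM acetal; MOM is preferred to benzyl because it offers no unhindered aryl C–H bonds to the borylation catalyst of step 4, withstands the bases of steps 5 to 8 and leaves under mild acid.

**Step 4**
Reactants: 5 1,2-dimethoxy-3-(methoxymethoxy)benzene
Product: 6 2-[3,4-dimethoxy-5-(methoxymethoxy)phenyl]-4,4,5,5-tetramethyl-1,3,2-dioxaborolane
Conditions: [Ir(OMe)(cod)]2 (1.5 mol %), 4,4'-di-tert-butyl-2,2'-bipyridine (3 mol %), B2pin2 (1.0 equiv), THF, 80 °C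
Reagents that add atoms: bis(pinacolato)diboron, CC1(C)OB(OC1(C)C)B1OC(C)(C)C(C)(C)O1
Why: Iridium-catalysed aromatic C–H borylation is governed by sterics: of the three ring C–H bonds only C5–H has no ortho substituent, so boron should enter para to the central methoxy group and give the 3,4,5-trioxygenated ring B pattern that electrophilic halogenation cannot reach.

**Step 5**
Reactants: 3 6-(methoxymethyl)-4-oxo-4H-pyran-3-yl trifluoromethanesulfonate, 6 2-[3,4-dimethoxy-5-(methoxymethoxy)phenyl]-4,4,5,5-tetramethyl-1,3,2-dioxaborolane
Product: 7 5-[3,4-dimethoxy-5-(methoxymethoxy)phenyl]-2-(methoxymethyl)-4H-pyran-4-one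
Conditions: Pd(dppf)Cl2 (5 mol %), K3PO4 (2 equiv), 1,4-dioxane/H2O (10:1), 80 °C
Reagents that add atoms: none
Why: Suzuki–Miyaura coupling: zerovalent palladium inserts readily into the electron-poor enol triflate next to the pyranone carbonyl, the same construction as the 3-halochromone route to isoflavones, and a phosphate base with little water limits triflate hydrolysis and pyranone opening.

**Step 6**
Reactants: 7 5-[3,4-dimethoxy-5-(methoxymethoxy)phenyl]-2-(methoxymethyl)-4H-pyran-4-one, 8 carbon dioxide
Product: 10 2-methoxy-2-{5-[3,4-dimethoxy-5-(methoxymethoxy)phenyl]-4-oxo-4H-pyran-2-yl}acetic acid (racemic), via lithium dienolate 9 (not isolated)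
Conditions: LiN(SiMe3)2 (1.1 equiv), THF, −78 °C; dry CO2, −78 to 0 °C; cold dilute aq. HCl to pH 3
Reagents that add atoms: carbon dioxide 8, O=C=O; LiN(SiMe3)2, [Li+].C[Si](C)(C)[N-][Si](C)(C)C (lithium of 9 only)
Why: Lateral (vinylogous) metalation and carboxylation of a 2-alkyl-4-pyranone: the C8–H bonds are gamma to the C4 carbonyl and further acidified by the methoxy group, the hindered amide does not add to the ring, and dienolate 9 takes up CO2 at the exocyclic gamma carbon because only that restores the pyranone; C8 forms racemic, which is irrelevant since it becomes an arene carbon in step 8.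

**Step 7**
Reactants: 10 2-methoxy-2-{5-[3,4-dimethoxy-5-(methoxymethoxy)phenyl]-4-oxo-4H-pyran-2-yl}acetic acid, 11 potassium methyl malonate (KO2CCH2CO2Me)
Product: 13 methyl 4-methoxy-3-oxo-4-{5-[3,4-dimethoxy-5-(methoxymethoxy)phenyl]-4-oxo-4H-pyran-2-yl}butanoate (racemic), via acyl imidazolide 12 (not isolated)
Conditions: 1,1'-carbonyldiimidazole (1.1 equiv), THF, rt; then KO2CCH2CO2Me (2 equiv), MgCl2 (2 equiv), Et3N (3 equiv), THF/MeCN, rt to 40 °C; cold dilute aq. HCl
Reagents that add atoms: potassium methyl malonate 11, COC(=O)CC(=O)[O-].[K+]; 1,1'-carbonyldiimidazole, O=C(n1ccnc1)n1ccnc1 (imidazolyl group of 12 only)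
Why: Masamune–Brooks homologation (decarboxylative Claisen condensation): acyl imidazolide 12 C-acylates the magnesium enolate of the malonate half-ester and loss of CO2 gives the beta-keto ester under nearly neutral conditions, which avoids strong base next to the very acidic C8–H and installs C6 and C5 in one operation with no regiochemical question.

**Step 8**
Reactants: 13 methyl 4-methoxy-3-oxo-4-{5-[3,4-dimethoxy-5-(methoxymethoxy)phenyl]-4-oxo-4H-pyran-2-yl}butanoate
Product: 15 3'-O-methoxymethylisoirigenin (5,7-dihydroxy-8-methoxy-3-[3,4-dimethoxy-5-(methoxymethoxy)phenyl]-4H-chromen-4-one), via triketone tautomer 14 (not isolated)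
Conditions: DBU (2 equiv), 4 Å MS, toluene (0.02 mol/L), 80 to 110 °C; cold aq. citric acid
Reagents that add atoms: none
Why: DBU ionises 13 reversibly, so the resting C6 enolate (whose ester is switched off) stays in proton-transfer equilibrium with the C8 anion, an extended dienolate spread over C8, C8a, C4a and the C4 oxygen in which the ester is still a neutral electrophile; a stoichiometric strong amide base is avoided because it would lock the unreactive C6,C8 dianion. C4a of this dienolate adds to ester carbon C5 and methoxide leaves (vinylogous Dieckmann–Claisen condensation) to give triketone 14, which enolises twice to the aromatic 5,7-diol, and at reflux the C6 enolate can reach the same bond by E1cB loss of methoxide to the acylketene, whose C7 enol is a dienylketene that closes by six-electron electrocyclisation. The closest known reaction type is the base-induced Claisen cyclisation of 3,5,7-tricarbonyl esters and of their pyranone-masked forms to acylphloroglucinols and 5,7-dihydroxychromones; the methoxy group on the chain is the only new element. Ring A closes in a 6-(enolexo)-exo-trig mode, no stereocentre is created, and the labile C8 centre and the transient C4a centre both vanish on aromatisation. The step needs acylation at C4a rather than at C8, at an oxygen or on another molecule: attack by C8 would give a four-membered ring, by O4 an eight-membered lactone and attack of C6 on C4 an anti-Bredt bicycle, so C4a is the only site that yields an unstrained ring, and dilution suppresses intermolecular addition to C2. The pyranone survives because the base is non-nucleophilic and the expelled methoxide is protonated at once by the far more acidic product, and since the O1–C8a bond is never broken the methoxy group can only end up at C8, not C6.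

**Step 9**
Reactants: 15 3'-O-methoxymethylisoirigenin
Product: 16 isoirigenin
Conditions: conc. HCl (cat.), MeOH, 50 °C
Reagents that add atoms: none
Why: Acid-catalysed acetal exchange removes the single MOM group, while the aryl methyl ethers, the chelated 5-OH and the chromone ring are inert to dilute methanolic HCl, which is far too mild for ring-opening isomerisation to the 6-methoxy series.

**Compound list**
1 | kojic acid | O=c1cc(CO)occ1O | starting material
2 | 6-(hydroxymethyl)-4-oxo-4H-pyran-3-yl trifluoromethanesulfonate | O=c1cc(CO)occ1OS(=O)(=O)C(F)(F)F | intermediate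
3 | 6-(methoxymethyl)-4-oxo-4H-pyran-3-yl trifluoromethanesulfonate | COCc1cc(=O)c(OS(=O)(=O)C(F)(F)F)co1 | intermediate
4 | 2,3-dimethoxyphenol | COc1cccc(O)c1OC | starting material
5 | 1,2-dimethoxy-3-(methoxymethoxy)benzene | COCOc1cccc(OC)c1OC | intermediate
6 | 2-[3,4-dimethoxy-5-(methoxymethoxy)phenyl]-4,4,5,5-tetramethyl-1,3,2-dioxaborolane | COCOc1cc(B2OC(C)(C)C(C)(C)O2)cc(OC)c1OC | intermediate
7 | 5-[3,4-dimethoxy-5-(methoxymethoxy)phenyl]-2-(methoxymethyl)-4H-pyran-4-one | COCc1cc(=O)c(-c2cc(OC)c(OC)c(OCOC)c2)co1 | intermediate
8 | carbon dioxide | O=C=O | starting material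
9 | lithium 5-[3,4-dimethoxy-5-(methoxymethoxy)phenyl]-2-(methoxymethylidene)-2H-pyran-4-olate (alkene geometry undefined) | COC=C1C=C([O-])C(=CO1)c1cc(OC)c(OC)c(OCOC)c1.[Li+] | intermediate
10 | 2-methoxy-2-{5-[3,4-dimethoxy-5-(methoxymethoxy)phenyl]-4-oxo-4H-pyran-2-yl}acetic acid (racemic) | COC(C(=O)O)c1cc(=O)c(-c2cc(OC)c(OC)c(OCOC)c2)co1 | intermediate
11 | potassium methyl malonate | COC(=O)CC(=O)[O-].[K+] | starting material
12 | 1-(2-methoxy-2-{5-[3,4-dimethoxy-5-(methoxymethoxy)phenyl]-4-oxo-4H-pyran-2-yl}acetyl)imidazole (racemic) | COC(C(=O)n1ccnc1)c1cc(=O)c(-c2cc(OC)c(OC)c(OCOC)c2)co1 | intermediate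
13 | methyl 4-methoxy-3-oxo-4-{5-[3,4-dimethoxy-5-(methoxymethoxy)phenyl]-4-oxo-4H-pyran-2-yl}butanoate (racemic, labile at C8) | COC(=O)CC(=O)C(OC)c1cc(=O)c(-c2cc(OC)c(OC)c(OCOC)c2)co1 | intermediate
14 | 3-[3,4-dimethoxy-5-(methoxymethoxy)phenyl]-8-methoxy-4aH-chromene-4,5,7(6H)-trione (racemic keto tautomer of 15) | COC1=C2OC=C(c3cc(OC)c(OC)c(OCOC)c3)C(=O)C2C(=O)CC1=O | intermediate
15 | 3'-O-methoxymethylisoirigenin | COc1cc(-c2coc3c(OC)c(O)cc(O)c3c2=O)cc(OCOC)c1OC | intermediate
16 | isoirigenin | COc1cc(-c2coc3c(OC)c(O)cc(O)c3c2=O)cc(O)c1OC | target

**Total step count:** 9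
**Longest linear sequence:** 7 (steps 1, 2, 5, 6, 7, 8, 9)

**Steps most likely to fail**

Step 8. The substrate may rest as its C6 enolate without closing. It may also be diverted by intermolecular conjugate addition of that enolate to C2 of a second pyranone, or by retro-Claisen cleavage of the C7–C8 bond by liberated methanol. The fallback makes the same C4a–C5 bond without base, through a pericyclic route. It sets out from acid 10, which is condensed with Meldrum's acid (EDC·HCl, DMAP, CH2Cl2, 0 °C to rt) to the acyl Meldrum's acid F1. In dilute refluxing toluene F1 should lose acetone and CO2 to give the acylketene F2. The C7 enol of F2 is a dienylketene that should close by six-electron electrocyclisation to 14 and tautomerise. The route is rejoined at 15.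

Step 6. The vinylogous beta-keto acid may lose CO2 during acidic isolation or during activation in step 7. Ring metalation at C2 may also erode the lateral deprotonation. The fallback never handles a carboxylic acid and builds the chain in another order, C7 and C6 first and C5 last. It sets out from 7, whose lateral anion (LiN(SiMe3)2, THF, −78 °C) is acylated with N-methoxy-N-methylacetamide to the methyl ketone F3. F3 is then converted with LiN(iPr)2 (3.2 equiv, THF, −78 to 0 °C) into its C8,C6 dianion. The terminal, more reactive carbanion of the dianion is carboxylated with dimethyl carbonate, which is gamma-acylation of a 1,3-dicarbonyl-type dianion. The route is rejoined at 13, so steps 6 and 7 are both bypassed.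

Step 2. Etherification of the electron-poor pyranyl carbinol may be sluggish, with silver-assisted hydrolysis of the triflate on long exposure. The fallback makes the ether by displacement instead of O-alkylation. It sets out from 1, which SOCl2 (neat, rt) converts to chlorokojic acid F4. NaOMe (2.2 equiv) in refluxing MeOH, with the ring shielded as its 5-oxido anion, then gives 5-hydroxy-2-(methoxymethyl)-4H-pyran-4-one F5. Triflation with Tf2O and pyridine in CH2Cl2 at 0 °C rejoins the route at 3. In this variant the oxygen on C8 comes from methoxide and not from kojic acid.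

**Further compounds**
F1 | step 8 | 5-(2-methoxy-2-{5-[3,4-dimethoxy-5-(methoxymethoxy)phenyl]-4-oxo-4H-pyran-2-yl}acetyl)-2,2-dimethyl-1,3-dioxane-4,6-dione (racemic) | COC(C(=O)C1C(=O)OC(C)(C)OC1=O)c1cc(=O)c(-c2cc(OC)c(OC)c(OCOC)c2)co1
F2 | step 8 | 4-methoxy-4-{5-[3,4-dimethoxy-5-(methoxymethoxy)phenyl]-4-oxo-4H-pyran-2-yl}buta-1-ene-1,3-dione (acylketene) | COC(C(=O)C=C=O)c1cc(=O)c(-c2cc(OC)c(OC)c(OCOC)c2)co1
F3 | step 6 | 1-methoxy-1-{5-[3,4-dimethoxy-5-(methoxymethoxy)phenyl]-4-oxo-4H-pyran-2-yl}propan-2-one (racemic) | COC(C(C)=O)c1cc(=O)c(-c2cc(OC)c(OC)c(OCOC)c2)co1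
F4 | step 2 | 2-(chloromethyl)-5-hydroxy-4H-pyran-4-one (chlorokojic acid) | O=c1cc(CCl)occ1O
F5 | step 2 | 5-hydroxy-2-(methoxymethyl)-4H-pyran-4-one | COCc1cc(=O)c(O)co1
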